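We decide to reckon these flasks by counting incoming ligand and to leave the rates aside.

| setting | alder | oak | midnight | summer | autumn |
|---|---|---|---|---|---|
| starting complex | 20 mM | 20 mM | 20 mM | 20 mM | 20 mM |
| incoming ligand | 5.1 mM | 39 mM | 10.0 mM | 30.0 mM | 50.0 mM |
| leaving ligand | 40 mM | 40 mM | 40.0 mM | 40.0 mM | 40.0 mM |
| remark | run made earlier | run made earlier |  |  |  |
| time |  |  | 8.0 h | 8.0 h | 8.0 h |

| run | time / h | complex with two exchanged / % | complex with one exchanged / % |
|---|---|---|---|
| alder | 0.667 | 3 | 8 |
| alder | 2.00 | 0 | 9 |
| alder | 4.00 | 5 | 9 |
| alder | 6.00 | 3 | 7 |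
| oak | 1.33 | 49 | 14 |
| oak | 3.00 | 60 | 7 |
| oak | 4.00 | 65 | 5 |
| oak | 6.00 | 66 | 8 |

(readings scatter by 2 percentage points)

- the numbers in the tables scatter with a standard deviation of 2 percentage points
- a reading or a percentage of leaving ligand counts all its forms, free or not

- complex with two exchanged at the end, in percent of the starting complex charged, for each flask in turn (midnight, summer, autumn)

Take the main process first: each starting complex takes up two incoming ligand and becomes complex with two exchanged. The yield then has a ceiling, the charged c(incoming ligand) divided by 2 times the charged c(starting complex). This gives 25.0 % in midnight and 75.0 % in summer. Autumn reckons to 125 %, but there the ligand exceeds the need, so starting complex is the limiting reagent and the ceiling is 100 %.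

Now add complex with one exchanged. Oak has a ceiling of 97.5 %, and its last two readings average 6.50 % of this complex. Each holds one ligand, so the correction costs 3.2 percentage points. Oak's complex with two exchanged reads 65 % and 66 %, averaging 65.5 %, which leaves a gap of 32 points, and the correction is much smaller than that gap.

We carry the gap as one number, read off oak's readings: 67.2 % is the fill, the share of the ceiling that complex with two exchanged holds once the readings level off. Alder reads lower, 2.75 % under a ceiling of 12.7 %, a fill of 21.6 %, but that level is read against a scatter of 2 points. Alder's fill would put midnight at 5.39 %. We commit to oak's fill and reckon 16.8 % for midnight, 50.4 % for summer and 67.2 % for autumn.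

The forecast says 7 %, 52 % and 84 %, on the suggestion that “the two-exchanged complex is removed nonlinearly”.

The flasks end at 17.1 %, 53.7 % and 68.5 %, under this scheme:

    starting complex + incoming ligand ⇌ leaving ligand + complex with one exchanged (K = 2.00, k = 0.0116 L mol⁻¹ s⁻¹)
    crystals ⇌ leaving ligand, rate k2*(cs2 - [leaving ligand]) while solid is left; crystals form when [leaving ligand] > cs2 (solubility = 15.0 mM, k = 0.00179 s⁻¹)
    2 incoming ligand → homo dimer (k = 1.95 × 10⁻⁴ L mol⁻¹ s⁻¹)
    2 starting complex → self-condensation product (k = 1.06 × 10⁻⁶ L mol⁻¹ s⁻¹)
    complex with one exchanged + incoming ligand ⇌ leaving ligand + complex with two exchanged (K = 42.1, k = 0.0321 L mol⁻¹ s⁻¹)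
    complex with two exchanged + incoming ligand ⇌ leaving ligand + complex with three exchanged (K = 5.00, k = 0.00110 L mol⁻¹ s⁻¹)

Measured against their ceilings, these are fills of 68.4 % in midnight and 71.6 % in summer. Put on autumn's ceiling, our fill gives 67.2 %, which is 1.3 points below that flask, where complex with three exchanged stands at 21.4 % at the end.

The data are simulated for substances that don't exist.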